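A small charge of solid L meets the catalyst J, and this meeting asked whether the solution can take it up.

L 0.0010 M; J 5.0 µM; Q 26 µM; time 2.0 h

    Z + J ⇌ G + J, rate k1*[Z]*[J] forward; the back reaction follows from the equilibrium constant (K1 = 2.65, k1 = 28800 M⁻¹ s⁻¹)
    G + J ⇌ D + J, rate k2*[J]*[G] forward; the back reaction follows from the equilibrium constant (K2 = 9.21, k2 = 27400 M⁻¹ s⁻¹)
    L ⇌ Z, rate k3*(cs3 - [Z]) while solid is left; crystals form when [Z] > cs3 (cs3 = 0.095 mM, k3 = 0.0299 s⁻¹)
    J + Q ⇌ J.Q, settled at all times (K4 = 15000 M⁻¹)
    Z ⇌ X (K5 = 0.75, k5 = 0.0179 s⁻¹)

- part of the L that has turned into other species by 2.0 h (what has only dissolved does not count)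
- how much G there is at 2.0 h, in percent of the L charged
- amount of G if the flask were left three thousand times as long, in percent of the L charged

- given per volume of solution although it is solid: L
- at the start none of L is in solution
- what has only dissolved of L counts as not reacted
- what has gone from Z into another species counts as reacted, even if it can come back
- run time (flask): 2.0 h

The first speaker counted lifetimes. She let Q hold back part of J, which leaves about 3.60 µM free, so a Z lives about 9.65 s against the turning into G. At its opening rate of dissolving, the solid lasts about 5.87 min. Both times are far shorter than the run, so she expected balance at the reading, which is thermodynamic control.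

The second speaker, who writes these minutes, asked where that balance stands while solid is present. By my reckoning, each Z in solution carries K1 of G, K1·K2 of D and K5 of X, so the dissolved total is 28.8 times Z. But crystals form when Z passes 9.50 % of the charge. Their product is the holding number, the most the solution takes up at balance, in charges: 2.74. In this flask it is more than one charge, so I committed to an empty solid. Then Z is one part of that total, so the conversion is 96.5 %, G is 9.20 %, and G after the long wait is 9.20 %.

The forecast gave 96.5 %, 9.2 % and 9.2 %, holding that “waiting longer changes nothing”.

This flask gives 96.5 %, 9.20 % and 9.20 %, with L at 0 % at 2.00 h. Its holding number rests on D: with the turning of G into D struck out, both ways, conversion falls from 96.5 % to 32.3 %. The reckoning reads that run too. The holding number shrinks to 0.418, less than one charge, and subtracting Z at its 9.50 % leaves an estimated 32.3 % reacted.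

The neighbour, charged with 0.0040 M of L, has a holding number of 0.684, less than one charge, so solid should stay and 66.0 % should react. The computed neighbour reaches 65.8 %, with 34 % of its L still there, solid or dissolved.

The constants are made up; no experiment stands behind them.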